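The isomer of the product stands in the oak run at 90.5% after 2.00 h and at 88.9% after 5.00 h, which is less than the 99.7% of the elm run at that time, so the examination opens there.

| flask | starting material | partner | remark | time |
|---|---|---|---|---|
| oak | 20 mM | 18 mM | run made earlier |  |
| elm | 20 mM | 72 mM | run made earlier |  |
| birch | 10 mM | 36 mM | run made earlier |  |
| flask | 20 mM | 36.0 mM |  | 6.0 h |

- oak (time / h: starting material / %, isomer of the product / %, target / %): 0.417: 47.6, 53.6, 0; 0.833: 23.7, 75.1, 0; 2.00: 7.7, 90.5, 2.3; 5.00: 8.9, 88.9, 0.9
- elm (time / h: starting material / %, isomer of the product / %, target / %): 0.417: 46.2, 53.2, 0.8; 0.833: 22.1, 77.4, 1.7; 2.00: 3.1, 97.0, 0; 5.00: 1.3, 99.7, 0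
- birch (time / h: starting material / %, isomer of the product / %, target / %): 0.417: 45.6, 54.5, 0.8; 0.833: 22.2, 77.8, 1.2; 2.00: 2.7, 96.8, 0.7; 5.00: 0, 99.9, 0.2

(scatter of a reading: 1 percentage point)

- a reading or a percentage of target counts all its forms, free or not
- the reaction counts as stopped when no species that holds the starting material changes by six tenths of a point or more over the second half of the time

- at 6.0 h, what has stopped the reaction, if anything has (it is still moving / forward and back rates have come level / the partner has run out first / all of the starting material has reacted)
- conversion of starting material at 6.0 h
- amount of isomer of the product at 6.0 h, in percent of the starting material charged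
- amount of target if the flask were left three thousand times as long, in percent of the starting material charged

Has the oak run used up its starting material? No, a reading of 8.9% still stands at the end, so something other than loss of starting material holds the isomer back.

What, then? Oak was charged with 18 mM of partner against 20 mM of starting material, a ratio of 0.900, and the isomer readings in oak level off near that fraction, as they would if each isomer took up one partner.

And the flask? There the partner charged over the starting material charged is 1.80, and this charge ratio, capped at one, is the ceiling on the isomer, so I put the ceiling at 100%, with 44.4% of the partner's own charge to spare.

But is the ceiling reached in time, given that a ceiling says nothing of speed? The starting material reads 23.7% in oak and 22.1% in elm at 0.833 h, though elm has 4.00 times the partner, so partner shows no hand in the pace, and the birch reading of 22.2% gives a half-life of 0.384 h; the flask's 6.0 h is 15.6 of those, which leaves hardly any starting material.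

And the target? Its highest reading is 2.3%, in oak, falling to 0.9% there against a scatter of 1 percentage point, so I expect none worth counting, and I say the flask ends with its starting material consumed.

The forecast gives all of the starting material has reacted, with conversion 99.8%, isomer 99.5%, a shade under my ceiling, and target 0.5% after the long wait, holding that “partner will not run out”.

The flask gives all of the starting material has reacted, with conversion >99.9%, isomer >99.9%, target 0% after the long wait, and 44% of the partner's charge left at 6.00 h.

    tight pair ⇌ loose pair (K = 0.330, k = 0.260 /s)
    crystals ⇌ target, rate k2*(cs2 - [target]) while solid is left; crystals form when [target] > cs2 (solubility = 9.90 mM, k = 0.950 /s)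
    partner + tight pair ⇌ target (K = 5.70 /M, k = 1800 /M/s)
    loose pair → decomposed reagent (k = 0.00370 /s)
    starting material ⇌ tight pair (K = 0.00240, k = 0.00280 /s)
    partner + loose pair → isomer of the product (k = 4300 /M/s)

Now take a neighbouring flask, with the same charge of partner and the same time but 50 mM of starting material. Its charge ratio is 0.720, under one, so the same reckoning puts the ceiling on the isomer at 72.0% of the starting material charged. This neighbouring flask gives 72.0% at 6.00 h. In this neighbouring flask partner, here the limiting reagent, stands at 0% of its charge, while of the starting material charged 26% is still there and 1.51% stands as decomposed reagent.

Readings and results stem from a simulated flask on assumed constants.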